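**Plan**

- Retrosynthesis: first the two ester C–O bonds (isovalerate on the chain oxygen, senecioate on the thenyl oxygen), then both C–S bonds of ring B, then the two C(sp)–C(sp) bonds between the three alkynes and the bond from ring A to the first alkyne.
- Enabling feature: ring B (the thiophene carrying the butynyl chain) is one sulfur plus four carbons that continue in a straight line into the exocyclic C≡C. These six carbons in a row on C5 of ring A (the thiophene carrying CH2O) are, without the sulfur, a conjugated triyne.
- Forward: ring A is bought as 5-bromothiophene-2-carbaldehyde; one Sonogashira and two Cadiot–Chodkiewicz couplings build a thienyl octatriyne; sulfide then closes ring B across the two alkynes next to ring A; the two esters go on last.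
- Protecting groups: the chain oxygen is carried as a bulky TBDPS ether and the thenyl hydroxyl is left free. This shields the far alkyne during ring closure and fixes the order of the two acylations.
- Stereochemistry: the target has no stereocentre and no stereogenic double bond (the senecioyl alkene carries two methyl groups), so nothing has to be set.

Key step: step 8

Remark on the chemistry: the six sp carbons of the triyne are called C1 to C6, counted from ring A (C1 on ring A, C6 on the CH2CH2O chain). Na2S·9H2O is assumed to supply the sulfur and, through its water, the two protons of ring B.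

**Route**

Step 1
Reactants: 1 5-bromothiophene-2-carbaldehyde; 2 ethynyltrimethylsilane
Product: 3 5-[(trimethylsilyl)ethynyl]thiophene-2-carbaldehyde
Conditions: PdCl2(PPh3)2 (cat.), CuI (cat.), Et3N, THF, 25 to 50 °C
Reagents that add atoms: none
Why: Sonogashira coupling, in which the formyl group activates the C–Br bond towards oxidative addition to zerovalent palladium and is itself inert to the amine and copper acetylide.

Step 2
Reactants: 3 5-[(trimethylsilyl)ethynyl]thiophene-2-carbaldehyde
Product: 5 (5-ethynylthiophen-2-yl)methanol, via silylalkynyl alcohol 4 (not isolated)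
Conditions: NaBH4, MeOH, 0 °C; then K2CO3, 25 °C
Reagents that add atoms: none
Why: Borohydride reduction of the aldehyde followed in the same flask by carbonate-catalysed methanolysis of the C(sp)–Si bond (protodesilylation), neither of which touches the thiophene or the alkyne.

Step 3
Reactants: 6 but-3-yn-1-ol
Product: 7 tert-butyl(but-3-yn-1-yloxy)diphenylsilane
Conditions: TBDPSCl, imidazole, CH2Cl2, 0 to 25 °C
Reagents that add atoms: tert-butyl(chloro)diphenylsilane, CC(C)(C)[Si](Cl)(c1ccccc1)c1ccccc1
Why: Imidazole-promoted silylation of a primary alcohol, giving a base-stable, bulky ether that should last through both copper couplings and the sulfide step.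

Step 4
Reactants: 7 tert-butyl(but-3-yn-1-yloxy)diphenylsilane
Product: 8 [(4-bromobut-3-yn-1-yl)oxy](tert-butyl)diphenylsilane
Conditions: NBS, AgNO3 (cat.), acetone, 25 °C, dark
Reagents that add atoms: N-bromosuccinimide, O=C1CCC(=O)N1Br
Why: Silver-catalysed electrophilic bromination of a terminal alkyne through its silver acetylide, a standard entry to 1-bromoalkynes that leaves the silyl ether alone.

Step 5
Reactants: 8 [(4-bromobut-3-yn-1-yl)oxy](tert-butyl)diphenylsilane; 2 ethynyltrimethylsilane
Product: 9 tert-butyl(diphenyl){[6-(trimethylsilyl)hexa-3,5-diyn-1-yl]oxy}silane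
Conditions: CuCl (cat.), NH2OH·HCl, n-BuNH2, Et2O/H2O, 0 °C, excess 2
Reagents that add atoms: none
Why: Cadiot–Chodkiewicz coupling of the copper acetylide of 2 with the bromoalkyne, with hydroxylamine keeping copper monovalent to suppress oxidative homocoupling and the low temperature and excess alkyne limiting loss of the trimethylsilyl group.

Step 6
Reactants: 9 tert-butyl(diphenyl){[6-(trimethylsilyl)hexa-3,5-diyn-1-yl]oxy}silane
Product: 10 [(6-bromohexa-3,5-diyn-1-yl)oxy](tert-butyl)diphenylsilane
Conditions: NBS, AgNO3 (cat.), acetone, 25 °C, dark; used at once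
Reagents that add atoms: N-bromosuccinimide, O=C1CCC(=O)N1Br
Why: Silver-catalysed bromodesilylation turns the C(sp)–SiMe3 bond directly into C(sp)–Br, so the unstable terminal diyne is never handled, while the O–Si bond of the TBDPS ether is not attacked.

Step 7
Reactants: 5 (5-ethynylthiophen-2-yl)methanol; 10 [(6-bromohexa-3,5-diyn-1-yl)oxy](tert-butyl)diphenylsilane
Product: 11 [5-(8-{[tert-butyl(diphenyl)silyl]oxy}octa-1,3,5-triyn-1-yl)thiophen-2-yl]methanol
Conditions: CuCl (cat.), NH2OH·HCl, n-BuNH2, CH2Cl2/H2O, 0 °C, slow addition of 10, dark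
Reagents that add atoms: none
Why: Cadiot–Chodkiewicz coupling of an aryl acetylene with a bromodiyne, the usual way to unsymmetrical triynes, which tolerates both the free thenyl hydroxyl and the silyl ether.

Step 8
Reactants: 11 [5-(8-{[tert-butyl(diphenyl)silyl]oxy}octa-1,3,5-triyn-1-yl)thiophen-2-yl]methanol
Product: 13 [5'-(4-{[tert-butyl(diphenyl)silyl]oxy}but-1-yn-1-yl)-2,2'-bithiophen-5-yl]methanol, via (Z)-enethiol 12 (not isolated)
Conditions: Na2S·9H2O (1.5 equiv), DMF, 0 to 25 °C, Ar, dark
Reagents that add atoms: sodium sulfide nonahydrate, O.O.O.O.O.O.O.O.O.[Na+].[Na+].[S-2]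
Why: Hydrosulfide, formed from Na2S and its water of crystallisation, should add anti across the thienyl-conjugated alkyne with sulfur on C1, the vinyl anion being stabilised by the remaining diyne and protonated by water to give (Z)-enethiol 12 (as its thiolate), whose sulfur then attacks C4 and, after protonation at C3, leaves aromatic ring B. This is the known base-mediated annulation of sulfide with conjugated 1,3-diynes and aryl polyynes to 2,5-disubstituted thiophenes, applied here to a thienyl triyne. Ring B closes in a 5-endo-dig mode, the S–C1 and S–C4 bonds both being made in this one operation and no C–C bond. No stereocentre is created; the anti course of the first addition matters only because it places sulfur cis to the diyne, as the closure requires. The step needs sulfur to bridge C1 and C4 and not C3 and C6: the thienyl-conjugated end is the more polarisable and electrophilic, C6 bears an electron-releasing sp3 carbon, the chain oxygen is capped as a bulky TBDPS ether so that no hydroxyl or alkoxide near C6 can guide hydrosulfide to the far alkyne, and first entry at C4 in place of C1 leads to the same ring. The remaining C5≡C6 alkyne is no longer part of a diyne and should resist further sulfide, and the silyl ether and free thenyl alcohol tolerate a basic medium that the two esters would not.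

Step 9
Reactants: 13 [5'-(4-{[tert-butyl(diphenyl)silyl]oxy}but-1-yn-1-yl)-2,2'-bithiophen-5-yl]methanol; 14 3-methylbut-2-enoic acid
Product: 15 [5'-(4-{[tert-butyl(diphenyl)silyl]oxy}but-1-yn-1-yl)-2,2'-bithiophen-5-yl]methyl 3-methylbut-2-enoate
Conditions: DCC, DMAP (cat.), CH2Cl2, 0 to 25 °C
Reagents that add atoms: none
Why: Steglich esterification of the only free hydroxyl, in which the acid is activated without acid chloride or trialkylamine so that the senecioyl double bond should stay in conjugation and the acid-sensitive thenyl C–O bond is not ionised.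

Step 10
Reactants: 15 [5'-(4-{[tert-butyl(diphenyl)silyl]oxy}but-1-yn-1-yl)-2,2'-bithiophen-5-yl]methyl 3-methylbut-2-enoate
Product: 16 [5'-(4-hydroxybut-1-yn-1-yl)-2,2'-bithiophen-5-yl]methyl 3-methylbut-2-enoate
Conditions: TBAF, AcOH, THF, 0 to 25 °C
Reagents that add atoms: none
Why: Fluoride-induced cleavage of the silyl ether, buffered with acetic acid so that the liberated alkoxide cannot transesterify or cleave the senecioate.

Step 11
Reactants: 16 [5'-(4-hydroxybut-1-yn-1-yl)-2,2'-bithiophen-5-yl]methyl 3-methylbut-2-enoate; 17 3-methylbutanoyl chloride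
Product: 18 4-[5'-({[3-methylbut-2-enoyl]oxy}methyl)-2,2'-bithiophen-5-yl]but-3-yn-1-yl 3-methylbutanoate (CNP0114739.0)
Conditions: pyridine, DMAP (cat.), CH2Cl2, 0 °C
Reagents that add atoms: none
Why: DMAP-catalysed acylation of a primary alcohol with an acid chloride, under which the senecioate, the alkyne and both thiophenes are inert.

**Compound list**

1 | 5-bromothiophene-2-carbaldehyde | O=Cc1ccc(Br)s1 | starting material
2 | ethynyltrimethylsilane | C#C[Si](C)(C)C | starting material
3 | 5-[(trimethylsilyl)ethynyl]thiophene-2-carbaldehyde | O=Cc1ccc(C#C[Si](C)(C)C)s1 | intermediate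
4 | {5-[(trimethylsilyl)ethynyl]thiophen-2-yl}methanol (formed in the flask in step 2) | OCc1ccc(C#C[Si](C)(C)C)s1 | intermediate
5 | (5-ethynylthiophen-2-yl)methanol | OCc1ccc(C#C)s1 | intermediate
6 | but-3-yn-1-ol | C#CCCO | starting material
7 | tert-butyl(but-3-yn-1-yloxy)diphenylsilane | C#CCCO[Si](c1ccccc1)(c1ccccc1)C(C)(C)C | intermediate
8 | [(4-bromobut-3-yn-1-yl)oxy](tert-butyl)diphenylsilane | BrC#CCCO[Si](c1ccccc1)(c1ccccc1)C(C)(C)C | intermediate
9 | tert-butyl(diphenyl){[6-(trimethylsilyl)hexa-3,5-diyn-1-yl]oxy}silane | C[Si](C)(C)C#CC#CCCO[Si](c1ccccc1)(c1ccccc1)C(C)(C)C | intermediate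
10 | [(6-bromohexa-3,5-diyn-1-yl)oxy](tert-butyl)diphenylsilane | BrC#CC#CCCO[Si](c1ccccc1)(c1ccccc1)C(C)(C)C | intermediate
11 | [5-(8-{[tert-butyl(diphenyl)silyl]oxy}octa-1,3,5-triyn-1-yl)thiophen-2-yl]methanol | OCc1ccc(C#CC#CC#CCCO[Si](c2ccccc2)(c2ccccc2)C(C)(C)C)s1 | intermediate
12 | {5-[(1Z)-8-{[tert-butyl(diphenyl)silyl]oxy}-1-sulfanyloct-1-ene-3,5-diyn-1-yl]thiophen-2-yl}methanol (formed in the flask in step 8, present as its sodium thiolate) | OCc1ccc(s1)/C(S)=C/C#CC#CCCO[Si](c2ccccc2)(c2ccccc2)C(C)(C)C | intermediate
13 | [5'-(4-{[tert-butyl(diphenyl)silyl]oxy}but-1-yn-1-yl)-2,2'-bithiophen-5-yl]methanol | OCc1ccc(-c2ccc(C#CCCO[Si](c3ccccc3)(c3ccccc3)C(C)(C)C)s2)s1 | intermediate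
14 | 3-methylbut-2-enoic acid | CC(C)=CC(=O)O | starting material
15 | [5'-(4-{[tert-butyl(diphenyl)silyl]oxy}but-1-yn-1-yl)-2,2'-bithiophen-5-yl]methyl 3-methylbut-2-enoate | CC(C)=CC(=O)OCc1ccc(-c2ccc(C#CCCO[Si](c3ccccc3)(c3ccccc3)C(C)(C)C)s2)s1 | intermediate
16 | [5'-(4-hydroxybut-1-yn-1-yl)-2,2'-bithiophen-5-yl]methyl 3-methylbut-2-enoate | CC(C)=CC(=O)OCc1ccc(-c2ccc(C#CCCO)s2)s1 | intermediate
17 | 3-methylbutanoyl chloride | CC(C)CC(=O)Cl | starting material
18 | 4-[5'-({[3-methylbut-2-enoyl]oxy}methyl)-2,2'-bithiophen-5-yl]but-3-yn-1-yl 3-methylbutanoate | CC(C)=CC(=O)OCc1ccc(-c2ccc(C#CCCOC(=O)CC(C)C)s2)s1 | target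

**Step count**

Total: 11 steps. Longest linear sequence: 9 steps (steps 3 to 11, from but-3-yn-1-ol).

**Steps most likely to fail**

Step 8. Hydrosulfide may enter at the alkyl terminus C6 and close across C3 to C6, which would put the sulfur bridge on the wrong pair of alkynes. Base-induced propargyl–allene isomerisation of the chain or a second sulfide addition may also consume the polyyne before ring closure. The fallback gives up the ring-forming event and sets out from 7. Sonogashira coupling of 7 with commercial 5'-bromo-2,2'-bithiophene-5-carbaldehyde (PdCl2(PPh3)2, CuI, Et3N, THF, 50 °C) should give 5'-(4-{[tert-butyl(diphenyl)silyl]oxy}but-1-yn-1-yl)-2,2'-bithiophene-5-carbaldehyde F1. Reduction with NaBH4 in MeOH/THF at 0 °C should then give 13, where the route resumes at step 9.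

Step 7. The bromodiyne may polymerise in the amine medium, and copper-mediated homocoupling of either partner may outrun the cross-coupling. The fallback moves the halide onto a monoyne and sets out from 5. Cadiot–Chodkiewicz coupling of 5 with commercial (bromoethynyl)triisopropylsilane (CuCl, NH2OH·HCl, n-BuNH2, 0 °C) should give {5-[4-(triisopropylsilyl)buta-1,3-diyn-1-yl]thiophen-2-yl}methanol F2. TBAF in THF at 0 °C should free [5-(buta-1,3-diyn-1-yl)thiophen-2-yl]methanol F3, which is kept in solution and coupled at once with bromoalkyne 8 under the same copper conditions. This comes back to the route at 11 and bypasses 9 and 10.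

Step 5. The trimethylsilyl group may be lost from 2 or from 9 in the aqueous amine, after which the freed diyne couples a second time or polymerises. The fallback makes the diyne by epoxide opening in place of an sp–sp coupling and sets out from 2. Hay oxidative homocoupling (CuCl, TMEDA, O2, acetone) should give 1,4-bis(trimethylsilyl)buta-1,3-diyne F4. MeLi·LiBr in THF removes one silyl group, and the resulting lithium butadiynide should open ethylene oxide in the presence of BF3·OEt2 at −78 °C to give 6-(trimethylsilyl)hexa-3,5-diyn-1-ol F5. Silylation with TBDPSCl and imidazole comes back to the route at 9.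

**Further compounds**

F1 | step 8 | 5'-(4-{[tert-butyl(diphenyl)silyl]oxy}but-1-yn-1-yl)-2,2'-bithiophene-5-carbaldehyde | O=Cc1ccc(-c2ccc(C#CCCO[Si](c3ccccc3)(c3ccccc3)C(C)(C)C)s2)s1
F2 | step 7 | {5-[4-(triisopropylsilyl)buta-1,3-diyn-1-yl]thiophen-2-yl}methanol | OCc1ccc(C#CC#C[Si](C(C)C)(C(C)C)C(C)C)s1
F3 | step 7 | [5-(buta-1,3-diyn-1-yl)thiophen-2-yl]methanol | OCc1ccc(C#CC#C)s1
F4 | step 5 | 1,4-bis(trimethylsilyl)buta-1,3-diyne | C[Si](C)(C)C#CC#C[Si](C)(C)C
F5 | step 5 | 6-(trimethylsilyl)hexa-3,5-diyn-1-ol | C[Si](C)(C)C#CC#CCCO
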